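C1 bears CO2Me; then C2, C3, C4, C5/C6/C7 (butenolide α/β/γ), C8, C9 (Me), C10, C11, C12 (iPr), C13, C14 (CHOH); C15 is the lactone C=O.
Enabling feature: in the 14-membered carbocycle the C14 hydroxyl neighbours C1 of a ring-E C1=C2 enoate whose ester lies cis to C3. This is the pattern an OH-guided trans-addition leaves on a C1≡C2 cycloalkyne, so the enoate is traced back to an alkyne and the ring is opened there.
Cuts, in order: C1–CO2Me (stannane carbonylation), C1≡C2 (ring-closing alkyne metathesis), C10–C11 (Suzuki), C12–C13 (Negishi), C14–C1 (ynone), C4–C5 and C5–C6 (thio-lactone enolate chemistry).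
Forward: the butenolide ring is built first on the C3–C10 fragment, the chain is joined at C10–C11, the 14-membered ring closes at C1≡C2, and tin and then CO2Me are placed on C1.
Stereochemistry: C7 comes from (R)-epichlorohydrin and C14 from Ru-catalysed transfer hydrogenation of an ynone. C9=C10 comes from syn-carboalumination, C11=C12 from syn-bromoboration with retentive couplings, and C1=C2 from trans-hydrostannation with retentive carbonylation.

Key step: step 16

Remark: C5 of the phenylsulfanyl lactones 12, 16 and 17 is expected as an epimer mixture and is drawn without descriptor, because this centre becomes sp2 in step 8.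

Step 1
Reactants: 1 (R)-epichlorohydrin; 2 ethynyl(trimethyl)silane
Product: 4 (2R)-1-chloro-5-(trimethylsilyl)pent-4-yn-2-ol, via lithium (trimethylsilyl)acetylide 3 (not isolated)
Conditions: 2, n-BuLi, THF, −78 °C; BF3·OEt2; then 1, −78 °C; aq NH4Cl
Reagents that add atoms: n-butyllithium, [Li]CCCC (supplies only the lithium of 3)
Why: BF3-promoted opening of a terminal epoxide by a lithium acetylide (Yamaguchi–Hirao alkynylation) occurs at the unsubstituted carbon at −78 °C, where C–Cl is inert, so the C7–O bond and its configuration are carried over unchanged.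

Step 2
Reactants: 4 (2R)-1-chloro-5-(trimethylsilyl)pent-4-yn-2-ol
Product: 5 (2R)-1-chloropent-4-yn-2-ol
Conditions: TBAF, AcOH (1:1), THF, 0 °C → rt
Reagents that add atoms: none
Why: This is a fluoride-induced protodesilylation of an alkynylsilane, and the acetic acid buffer keeps the medium too weakly basic for premature closure of the chlorohydrin to the epoxide.

Step 3
Reactants: 5 (2R)-1-chloropent-4-yn-2-ol
Product: 7 (2R,4E)-1-chloro-5-iodo-4-methylpent-4-en-2-ol, via (E)-alkenyl(dimethyl)alane O-aluminate 6 (not isolated)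
Conditions: AlMe3 (3 equiv), Cp2ZrCl2 (0.25 equiv), CH2Cl2, 0 °C → rt; then I2, THF, −30 → 0 °C
Reagents that add atoms: trimethylaluminium, C[Al](C)C; iodine, II
Why: Zirconium-catalysed Negishi carboalumination adds Me and Al syn across the terminal alkyne with Al at the terminus (the hydroxyl is masked in situ as its aluminium alkoxide), and iodinolysis with retention fixes the (E)-C9=C10 geometry.

Step 4
Reactants: 7 (2R,4E)-1-chloro-5-iodo-4-methylpent-4-en-2-ol
Product: 8 (2R)-2-[(2E)-3-iodo-2-methylprop-2-en-1-yl]oxirane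
Conditions: K2CO3, MeOH, 0 °C → rt
Reagents that add atoms: none
Why: Intramolecular Williamson displacement of chloride by the C7 alkoxide (3-exo-tet) closes the epoxide without breaking C7–O, so the configuration is kept, and the alkenyl iodide is inert to carbonate.

Step 5
Reactants: 8 (2R)-2-[(2E)-3-iodo-2-methylprop-2-en-1-yl]oxirane; 9 (phenylsulfanyl)acetic acid
Product: 12 (5R)-5-[(2E)-3-iodo-2-methylprop-2-en-1-yl]-3-(phenylsulfanyl)oxolan-2-one, via dilithiated (phenylsulfanyl)acetate 10 (not isolated), via (4R,6E)-4-hydroxy-7-iodo-6-methyl-2-(phenylsulfanyl)hept-6-enoic acid 11 (not isolated)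
Conditions: 9, LDA (2.1 equiv), THF, 0 °C; then 8, 0 °C → rt; 1 M HCl; then p-TsOH (cat.), toluene, 50 °C
Reagents that add atoms: lithium diisopropylamide, [Li]N(C(C)C)C(C)C (supplies only the lithium of 10)
Why: The sulfur-stabilised carboxylate dianion opens the epoxide at its terminal carbon (SN2, forming C5–C6) and acid-catalysed 5-exo-trig lactonisation follows, the standard entry to α-phenylsulfanyl γ-lactones, with C7 untouched and the new C5 centre erased later.

Step 6
Reactants: 13 pent-3-yn-1-ol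
Product: 14 5-iodopent-2-yne
Conditions: I2, PPh3, imidazole, CH2Cl2, 0 °C → rt
Reagents that add atoms: iodine, II
Why: Appel-type iodination of a primary alcohol proceeds through the alkoxyphosphonium salt under near-neutral conditions that leave the internal alkyne alone.

Step 7
Reactants: 12 (5R)-5-[(2E)-3-iodo-2-methylprop-2-en-1-yl]-3-(phenylsulfanyl)oxolan-2-one; 14 5-iodopent-2-yne
Product: 16 (5R)-5-[(2E)-3-iodo-2-methylprop-2-en-1-yl]-3-(pent-3-yn-1-yl)-3-(phenylsulfanyl)oxolan-2-one, via lithium enolate of the lactone 15 (not isolated)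
Conditions: LDA (1.1 equiv), THF/HMPA, −78 °C; then 14 (1.5 equiv), −78 → 0 °C
Reagents that add atoms: lithium diisopropylamide, [Li]N(C(C)C)C(C)C (supplies only the lithium of 15)
Why: SN2 alkylation of the soft, sulfur-stabilised lactone enolate with a primary iodide (favoured over E2 by the polar cosolvent) forms C4–C5, and the quaternary C5 centre, expected mainly anti to the C7 side chain, is of no consequence because step 8 destroys it.

Step 8
Reactants: 16 (5R)-5-[(2E)-3-iodo-2-methylprop-2-en-1-yl]-3-(pent-3-yn-1-yl)-3-(phenylsulfanyl)oxolan-2-one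
Product: 18 (5R)-5-[(2E)-3-iodo-2-methylprop-2-en-1-yl]-3-(pent-3-yn-1-yl)furan-2(5H)-one, via α-benzenesulfinyl lactone 17 (not isolated)
Conditions: mCPBA (1.0 equiv), CH2Cl2, −78 → 0 °C; aq NaHCO3; then toluene, 110 °C
Reagents that add atoms: mCPBA, OOC(=O)c1cccc(Cl)c1 (its oxygen sits in 17 only and leaves again on elimination)
Why: Low-temperature S-oxidation is followed by thermal syn-elimination of the sulfoxide (Ei), which takes a ring C6–H and gives the conjugated endocyclic butenolide as is usual for α-alkyl-α-sulfinyl lactones, while C7 is not involved.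

Step 9
Reactants: 19 3-methylbut-1-yne
Product: 21 2-[(1Z)-2-bromo-3-methylbut-1-en-1-yl]-4,4,5,5-tetramethyl-1,3,2-dioxaborolane, via (Z)-(2-bromo-3-methylbut-1-enyl)dibromoborane 20 (not isolated)
Conditions: BBr3 (1.05 equiv), CH2Cl2, −78 °C → rt; then pinacol, 0 °C → rt
Reagents that add atoms: boron tribromide, BrB(Br)Br; pinacol, CC(C)(O)C(C)(C)O
Why: Syn-bromoboration of a terminal alkyne puts boron on the terminus (C11) and bromine on C12 on the same side, and immediate esterification with pinacol freezes the (Z)-geometry.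

Step 10
Reactants: 21 2-[(1Z)-2-bromo-3-methylbut-1-en-1-yl]-4,4,5,5-tetramethyl-1,3,2-dioxaborolane; 22 (2-ethoxy-2-oxoethyl)zinc bromide
Product: 23 ethyl (3E)-4-methyl-3-[(4,4,5,5-tetramethyl-1,3,2-dioxaborolan-2-yl)methylidene]pentanoate
Conditions: 22 (1.5 equiv), Pd(Pt-Bu3)2 (3 mol %), THF, rt
Reagents that add atoms: none
Why: Negishi coupling of the Reformatsky reagent at C–Br proceeds with retention under a bulky, electron-rich Pd catalyst, while the pinacol boronate stays silent without base, so C12–C13 is formed cis to boron.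

Step 11
Reactants: 23 ethyl (3E)-4-methyl-3-[(4,4,5,5-tetramethyl-1,3,2-dioxaborolan-2-yl)methylidene]pentanoate
Product: 24 (3E)-N-methoxy-N,4-dimethyl-3-[(4,4,5,5-tetramethyl-1,3,2-dioxaborolan-2-yl)methylidene]pentanamide
Conditions: MeNH(OMe)·HCl (2 equiv), i-PrMgCl (4 equiv), THF, −20 °C, premixed; then 23, −20 → 0 °C
Reagents that add atoms: N,O-dimethylhydroxylamine hydrochloride, CNOC.Cl
Why: Ester aminolysis by the pre-formed magnesium amide (Weinreb amide synthesis) leaves no free alkyl Grignard reagent in solution that could attack boron.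

Step 12
Reactants: 24 (3E)-N-methoxy-N,4-dimethyl-3-[(4,4,5,5-tetramethyl-1,3,2-dioxaborolan-2-yl)methylidene]pentanamide; 25 prop-1-yn-1-ylmagnesium bromide
Product: 26 (6E)-6-(propan-2-yl)-7-(4,4,5,5-tetramethyl-1,3,2-dioxaborolan-2-yl)hept-6-en-2-yn-4-one
Conditions: 25 (1.3 equiv, 0.5 M in THF), THF, −20 → 0 °C; inverse quench into cold 1 M NaHSO4
Reagents that add atoms: none
Why: Weinreb ketone synthesis stops at the chelated tetrahedral adduct, the weakly nucleophilic alkynyl Grignard reagent should spare the pinacol boronate at or below 0 °C, and the acidic quench suppresses amine addition to the ynone and migration of C11=C12.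

Step 13
Reactants: 26 (6E)-6-(propan-2-yl)-7-(4,4,5,5-tetramethyl-1,3,2-dioxaborolan-2-yl)hept-6-en-2-yn-4-one
Product: 27 (4S,6E)-6-(propan-2-yl)-7-(4,4,5,5-tetramethyl-1,3,2-dioxaborolan-2-yl)hept-6-en-2-yn-4-ol
Conditions: (S,S)-[Ru(p-cymene)(TsDPEN)] (3 mol %), i-PrOH, rt
Reagents that add atoms: none
Why: Base-free Noyori asymmetric transfer hydrogenation of an alkynyl ketone delivers H through the six-membered Ru–H/N–H transition state with the alkyne in the place usually taken by an aryl group, so the (S,S)-catalyst should set (S)-C14 without touching alkyne, alkene or boronate.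

Step 14
Reactants: 27 (4S,6E)-6-(propan-2-yl)-7-(4,4,5,5-tetramethyl-1,3,2-dioxaborolan-2-yl)hept-6-en-2-yn-4-ol
Product: 28 2-[(1E,4S)-4-(tert-butyldimethylsilyloxy)-2-(propan-2-yl)hept-1-en-5-yn-1-yl]-4,4,5,5-tetramethyl-1,3,2-dioxaborolane
Conditions: TBSCl, imidazole, DMAP (cat.), CH2Cl2, rt
Reagents that add atoms: tert-butyldimethylsilyl chloride, CC(C)(C)[Si](C)(C)Cl
Why: Standard imidazole-mediated O-silylation of a secondary propargylic alcohol masks the protic group ahead of the coupling and the metathesis and does not affect C14.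

Step 15
Reactants: 18 (5R)-5-[(2E)-3-iodo-2-methylprop-2-en-1-yl]-3-(pent-3-yn-1-yl)furan-2(5H)-one; 28 2-[(1E,4S)-4-(tert-butyldimethylsilyloxy)-2-(propan-2-yl)hept-1-en-5-yn-1-yl]-4,4,5,5-tetramethyl-1,3,2-dioxaborolane
Product: 29 (5R)-5-[(2E,4E,7S)-7-(tert-butyldimethylsilyloxy)-2-methyl-5-(propan-2-yl)deca-2,4-dien-8-yn-1-yl]-3-(pent-3-yn-1-yl)furan-2(5H)-one
Conditions: Pd(dppf)Cl2·CH2Cl2 (5 mol %), aq K3PO4 (2 equiv), THF, degassed, rt
Reagents that add atoms: none
Why: Suzuki–Miyaura coupling of an alkenyl iodide with an alkenyl boronate retains geometry at both sp2 carbons, forming C10–C11 and the (9E,11E)-diene with C13 cis to C10, and phosphate at room temperature is chosen to spare the base-sensitive C7–H.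

Step 16
Reactants: 29 (5R)-5-[(2E,4E,7S)-7-(tert-butyldimethylsilyloxy)-2-methyl-5-(propan-2-yl)deca-2,4-dien-8-yn-1-yl]-3-(pent-3-yn-1-yl)furan-2(5H)-one
Product: 30 (7R,14S)-cycloalkyne: 14-membered carbocycle C1–C14 with C1≡C2 and the C5–C7 butenolide bridge and the (9E,11E)-diene and C14–OTBS
Conditions: [Mo(≡CC6H4-4-OMe)(OSiPh3)3] (10 mol %), powdered MS 5 Å, toluene (2 mM), rt → 60 °C
Reagents that add atoms: none
Why: The molybdenum alkylidyne adds [2+2] to one propynyl end of 29, the metallacyclobutadiene opens productively, and the substrate-bound alkylidyne engages the second propynyl end in the same way, so C1≡C2 forms and but-2-yne leaves; this is ring-closing alkyne metathesis, whose closest known type is the closure of methyl-capped diynes to 12- to 20-membered cycloalkynes with silanolate-supported Mo alkylidynes. The only ring formed is the 14-membered carbocycle, closed by an intramolecular [2+2]/retro-[2+2] sequence that leaves the new triple bond endocyclic. No stereocentre is created, C7 is remote from the metal, and the propargylic C14–O bond is shielded as its bulky silyl ether. Selectivity for alkynes over the three C=C bonds is inherent, because alkylidynes do not form productive metallacycles with alkenes, so the diene and the butenolide keep their geometry. Cyclisation must outrun acyclic oligomerisation: high dilution and capture of but-2-yne by the 5 Å sieves pull the equilibrium toward the ring, and the ring-cis C11=C12 bond together with the C5–C7 butenolide segment folds the chain so that both termini approach each other.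

Step 17
Reactants: 30 (7R,14S)-cycloalkyne silyl ether
Product: 31 (7R,14S)-cycloalkynol: as 30 but C14–OH
Conditions: HF·pyridine, pyridine/THF, 0 °C → rt
Reagents that add atoms: none
Why: Acidic fluoride desilylation cleaves the secondary silyl ether, and the non-basic medium avoids deprotonation at C7 of the butenolide.

Step 18
Reactants: 31 (7R,14S)-cycloalkynol
Product: 32 (1Z,7R,14S)-1-(tributylstannyl)cycloalkenol: ring-E C1=C2 with SnBu3 on C1 cis to C3 and C14–OH free
Conditions: [Cp*RuCl]4 (2.5 mol %), Bu3SnH (1.15 equiv, slow addition), CH2Cl2, rt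
Reagents that add atoms: tributyltin hydride, CCCC[SnH](CCCC)CCCC
Why: In ruthenium-catalysed trans-hydrostannation a hydrogen bond from the C14–OH to the chloride ligand orients the stannane so that tin goes to the proximal C1 and hydrogen to the opposite face at C2, giving the ring-E alkene, while the diene, whose C13 substituent points inward, cannot adopt the s-cis form needed to sequester the catalyst.

Step 19
Reactants: 32 (1Z,7R,14S)-1-(tributylstannyl)cycloalkenol
Product: 33 target CNP0173999.1 (1Z,7R,9E,11E,14S)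
Conditions: Pd(OAc)2 (10 mol %), AsPh3 (20 mol %), 1,4-benzoquinone (1.5 equiv), CF3CO2H (cat.), CO (1 atm), MeOH, rt
Reagents that add atoms: carbon monoxide, [C-]#[O+]; methanol, CO
Why: Oxidative Pd-catalysed methoxycarbonylation of the alkenylstannane (Sn-to-Pd(II) transmetalation, CO insertion, methanolysis, reoxidation by benzoquinone) proceeds with retention of alkene geometry and tolerates the free allylic hydroxyl, so the ester ends up cis to C3.

Compound list
1 | (R)-epichlorohydrin | ClC[C@H]1CO1 | starting material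
2 | ethynyl(trimethyl)silane | C#C[Si](C)(C)C | starting material
3 | lithium (trimethylsilyl)acetylide | [Li]C#C[Si](C)(C)C | intermediate
4 | (2R)-1-chloro-5-(trimethylsilyl)pent-4-yn-2-ol | ClC[C@H](O)CC#C[Si](C)(C)C | intermediate
5 | (2R)-1-chloropent-4-yn-2-ol | ClC[C@H](O)CC#C | intermediate
6 | (E)-alkenyl(dimethyl)alane O-aluminate from 5 | ClC[C@H](O[Al](C)C)C/C(C)=C/[Al](C)C | intermediate
7 | (2R,4E)-1-chloro-5-iodo-4-methylpent-4-en-2-ol | ClC[C@H](O)C/C(C)=C/I | intermediate
8 | (2R)-2-[(2E)-3-iodo-2-methylprop-2-en-1-yl]oxirane | I/C=C(C)/C[C@@H]1CO1 | intermediate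
9 | (phenylsulfanyl)acetic acid | OC(=O)CSc1ccccc1 | starting material
10 | dilithiated (phenylsulfanyl)acetate | [Li]OC(=O)C([Li])Sc1ccccc1 | intermediate
11 | (4R,6E)-4-hydroxy-7-iodo-6-methyl-2-(phenylsulfanyl)hept-6-enoic acid | OC(=O)C(Sc1ccccc1)C[C@H](O)C/C(C)=C/I | intermediate
12 | (5R)-5-[(2E)-3-iodo-2-methylprop-2-en-1-yl]-3-(phenylsulfanyl)oxolan-2-one | O=C1C(Sc2ccccc2)C[C@@H](C/C(C)=C/I)O1 | intermediate
13 | pent-3-yn-1-ol | CC#CCCO | starting material
14 | 5-iodopent-2-yne | CC#CCCI | intermediate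
15 | lithium enolate of lactone 12 | [Li]OC1=C(Sc2ccccc2)C[C@@H](C/C(C)=C/I)O1 | intermediate
16 | (5R)-5-[(2E)-3-iodo-2-methylprop-2-en-1-yl]-3-(pent-3-yn-1-yl)-3-(phenylsulfanyl)oxolan-2-one | CC#CCCC1(Sc2ccccc2)C[C@@H](C/C(C)=C/I)OC1=O | intermediate
17 | (5R)-3-(benzenesulfinyl)-5-[(2E)-3-iodo-2-methylprop-2-en-1-yl]-3-(pent-3-yn-1-yl)oxolan-2-one | CC#CCCC1(S(=O)c2ccccc2)C[C@@H](C/C(C)=C/I)OC1=O | intermediate
18 | (5R)-5-[(2E)-3-iodo-2-methylprop-2-en-1-yl]-3-(pent-3-yn-1-yl)furan-2(5H)-one | CC#CCCC1=C[C@@H](C/C(C)=C/I)OC1=O | intermediate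
19 | 3-methylbut-1-yne | CC(C)C#C | starting material
20 | (Z)-(2-bromo-3-methylbut-1-enyl)dibromoborane | CC(C)/C(Br)=C/B(Br)Br | intermediate
21 | 2-[(1Z)-2-bromo-3-methylbut-1-en-1-yl]-4,4,5,5-tetramethyl-1,3,2-dioxaborolane | CC(C)/C(Br)=C/B1OC(C)(C)C(C)(C)O1 | intermediate
22 | (2-ethoxy-2-oxoethyl)zinc bromide | CCOC(=O)C[Zn]Br | starting material
23 | ethyl (3E)-4-methyl-3-[(4,4,5,5-tetramethyl-1,3,2-dioxaborolan-2-yl)methylidene]pentanoate | CC(C)/C(CC(=O)OCC)=C/B1OC(C)(C)C(C)(C)O1 | intermediate
24 | (3E)-N-methoxy-N,4-dimethyl-3-[(4,4,5,5-tetramethyl-1,3,2-dioxaborolan-2-yl)methylidene]pentanamide | CC(C)/C(CC(=O)N(C)OC)=C/B1OC(C)(C)C(C)(C)O1 | intermediate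
25 | prop-1-yn-1-ylmagnesium bromide | CC#C[Mg]Br | starting material
26 | (6E)-6-(propan-2-yl)-7-(4,4,5,5-tetramethyl-1,3,2-dioxaborolan-2-yl)hept-6-en-2-yn-4-one | CC(C)/C(CC(=O)C#CC)=C/B1OC(C)(C)C(C)(C)O1 | intermediate
27 | (4S,6E)-6-(propan-2-yl)-7-(4,4,5,5-tetramethyl-1,3,2-dioxaborolan-2-yl)hept-6-en-2-yn-4-ol | CC(C)/C(C[C@H](O)C#CC)=C/B1OC(C)(C)C(C)(C)O1 | intermediate
28 | 2-[(1E,4S)-4-(tert-butyldimethylsilyloxy)-2-(propan-2-yl)hept-1-en-5-yn-1-yl]-4,4,5,5-tetramethyl-1,3,2-dioxaborolane | CC(C)/C(C[C@H](O[Si](C)(C)C(C)(C)C)C#CC)=C/B1OC(C)(C)C(C)(C)O1 | intermediate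
29 | (5R)-5-[(2E,4E,7S)-7-(tert-butyldimethylsilyloxy)-2-methyl-5-(propan-2-yl)deca-2,4-dien-8-yn-1-yl]-3-(pent-3-yn-1-yl)furan-2(5H)-one | CC#CCCC1=C[C@@H](C/C(C)=C/C=C(/C(C)C)C[C@H](O[Si](C)(C)C(C)(C)C)C#CC)OC1=O | intermediate
30 | (7R,14S)-14-membered cycloalkyne, C1≡C2, C14–OTBS | C1#CCCC2=C[C@@H](C/C(C)=C/C=C(/C(C)C)C[C@@H]1O[Si](C)(C)C(C)(C)C)OC2=O | intermediate
31 | (7R,14S)-14-membered cycloalkynol, C14–OH | C1#CCCC2=C[C@@H](C/C(C)=C/C=C(/C(C)C)C[C@@H]1O)OC2=O | intermediate
32 | (1Z,7R,14S)-C1-tributylstannyl cycloalkenol | CCCC[Sn](CCCC)(CCCC)/C1=C\CCC2=C[C@@H](C/C(C)=C/C=C(/C(C)C)C[C@@H]1O)OC2=O | intermediate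
33 | CNP0173999.1 (1Z,7R,9E,11E,14S) | COC(=O)/C1=C\CCC2=C[C@@H](C/C(C)=C/C=C(/C(C)C)C[C@@H]1O)OC2=O | target

Total step count: 19.
Longest linear sequence: 12 steps (1, 2, 3, 4, 5, 7, 8, 15, 16, 17, 18, 19). The boronate branch (steps 9–14) joins at step 15 and step 6 feeds step 7.

Steps most likely to fail

Step 16. Alkyne metathesis is reversible, so strain in the polyunsaturated 14-membered ring may push the equilibrium toward acyclic and cyclic oligomers, or the hindered propargylic terminus may be engaged too slowly.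
- The fallback makes C1≡C2 intermolecularly and closes the ring irreversibly at another bond.
- It sets out from 18 and 28 (28 in excess). Alkyne cross-metathesis with the same class of Mo alkylidyne over 5 Å sieves should give the open-chain iodo-boronate (5R)-5-[(2E)-3-iodo-2-methylprop-2-en-1-yl]-3-[(5S,7E)-5-(tert-butyldimethylsilyloxy)-7-(propan-2-yl)-8-(4,4,5,5-tetramethyl-1,3,2-dioxaborolan-2-yl)oct-7-en-3-yn-1-yl]furan-2(5H)-one F1.
- An intramolecular Suzuki–Miyaura coupling at C10–C11 under high dilution (Pd(dppf)Cl2, aq K3PO4, THF) then closes the macrocycle under kinetic control and rejoins the route at 30.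

Step 12. The Grignard reagent may complex or attack the boronate, or merely enolise the doubly activated C13 methylene, so that acylation stalls or C11=C12 drifts into conjugation.
- The fallback uses an oxidation-level detour through a far more electrophilic carbonyl and sets out from 23.
- DIBAL-H (CH2Cl2, −78 °C) should give the aldehyde (3E)-4-methyl-3-[(4,4,5,5-tetramethyl-1,3,2-dioxaborolan-2-yl)methylidene]pentanal F2.
- F2 takes up 25 at −78 °C, where boron is not touched, to give the racemic carbinol rac-(6E)-6-(propan-2-yl)-7-(4,4,5,5-tetramethyl-1,3,2-dioxaborolan-2-yl)hept-6-en-2-yn-4-ol F3.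
- Buffered Dess–Martin oxidation of F3 rejoins the route at 26.

Step 15. The aqueous base may deprotonate the butenolide at C7, eroding the configuration, or open the lactone, and protodeborylation of the hindered boronate may compete.
- The fallback runs the coupling before the butenolide double bond exists, when C7–H is not acidic, and sets out from 16 and 28.
- The same Suzuki–Miyaura conditions should give the saturated lactone (5R)-5-[(2E,4E,7S)-7-(tert-butyldimethylsilyloxy)-2-methyl-5-(propan-2-yl)deca-2,4-dien-8-yn-1-yl]-3-(pent-3-yn-1-yl)-3-(phenylsulfanyl)oxolan-2-one F4.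
- One equivalent of mCPBA at −78 °C oxidises sulfur much faster than the diene and gives the sulfoxide (5R)-3-(benzenesulfinyl)-5-[(2E,4E,7S)-7-(tert-butyldimethylsilyloxy)-2-methyl-5-(propan-2-yl)deca-2,4-dien-8-yn-1-yl]-3-(pent-3-yn-1-yl)oxolan-2-one F5.
- Thermolysis of F5 in toluene rejoins the route at 29.

Further compounds
F1 | step 16 | (5R)-5-[(2E)-3-iodo-2-methylprop-2-en-1-yl]-3-[(5S,7E)-5-(tert-butyldimethylsilyloxy)-7-(propan-2-yl)-8-(4,4,5,5-tetramethyl-1,3,2-dioxaborolan-2-yl)oct-7-en-3-yn-1-yl]furan-2(5H)-one | CC(C)/C(C[C@H](O[Si](C)(C)C(C)(C)C)C#CCCC1=C[C@@H](C/C(C)=C/I)OC1=O)=C/B2OC(C)(C)C(C)(C)O2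
F2 | step 12 | (3E)-4-methyl-3-[(4,4,5,5-tetramethyl-1,3,2-dioxaborolan-2-yl)methylidene]pentanal | CC(C)/C(CC=O)=C/B1OC(C)(C)C(C)(C)O1
F3 | step 12 | rac-(6E)-6-(propan-2-yl)-7-(4,4,5,5-tetramethyl-1,3,2-dioxaborolan-2-yl)hept-6-en-2-yn-4-ol | CC(C)/C(CC(O)C#CC)=C/B1OC(C)(C)C(C)(C)O1
F4 | step 15 | (5R)-5-[(2E,4E,7S)-7-(tert-butyldimethylsilyloxy)-2-methyl-5-(propan-2-yl)deca-2,4-dien-8-yn-1-yl]-3-(pent-3-yn-1-yl)-3-(phenylsulfanyl)oxolan-2-one | CC#CCCC1(Sc2ccccc2)C[C@@H](C/C(C)=C/C=C(/C(C)C)C[C@H](O[Si](C)(C)C(C)(C)C)C#CC)OC1=O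
F5 | step 15 | (5R)-3-(benzenesulfinyl)-5-[(2E,4E,7S)-7-(tert-butyldimethylsilyloxy)-2-methyl-5-(propan-2-yl)deca-2,4-dien-8-yn-1-yl]-3-(pent-3-yn-1-yl)oxolan-2-one | CC#CCCC1(S(=O)c2ccccc2)C[C@@H](C/C(C)=C/C=C(/C(C)C)C[C@H](O[Si](C)(C)C(C)(C)C)C#CC)OC1=O
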